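The numbers are made up; the rest is arithmetic.

Two questions are asked of each of the two flasks, green and red: what there is most of at the end, and how much of it.

- green: left-handed substrate 0.20 M; solid reagent 1.50 equiv; free catalyst 9.5 mol%; right-handed substrate 0.20 M; temperature 0 °C; time 2.5 min
- red: left-handed substrate 0.20 M; solid reagent 1.50 equiv; free catalyst 9.5 mol%; right-handed substrate 0.20 M; temperature 10 °C; time 2.5 min

* which of these there is most of at the end, counted by the substrate in it, green (left-handed product / right-handed product / catalyst intermediate B / right-handed substrate)
* which of these there is most of at the end, counted by the substrate in it, red (left-handed product / right-handed product / catalyst intermediate B / right-handed substrate)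
* amount of the one of these that there is most of at the end, in percent of the left-handed substrate and right-handed substrate together charged, green
* amount of the one of these that there is most of at the end, in percent of the left-handed substrate and right-handed substrate together charged, red

- free catalyst is single-handed; left-handed substrate and right-handed substrate are mirror images of each other, charged as a racemate, each of them at the stated concentration
- as a solid, counted per litre of solution: solid reagent
- constants are those at 0 °C; use the activation energies and enthalpies for any other temperature
- at the start none of the solid reagent is in solution

    free catalyst + right-handed substrate ⇌ catalyst intermediate B (K1 = 2.7 /M, k1 = 320 /M/s, Ea1 = 40.0 kJ/mol, ΔH1 = 2.00 kJ/mol)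
    coupling partner + catalyst intermediate B → free catalyst + right-handed product (k2 = 0.47 /M/s, Ea2 = 48.0 kJ/mol)
    coupling partner + catalyst intermediate A → free catalyst + left-handed product (k3 = 2.9 /M/s, Ea3 = 52.0 kJ/mol)
    solid reagent ⇌ coupling partner, rate k4*(cs4 - [coupling partner]) while solid is left; crystals form when [coupling partner] > cs4 (cs4 = 0.19 M, k4 = 0.10 /s)
    free catalyst + left-handed substrate ⇌ catalyst intermediate A (K5 = 11 /M, k5 = 270 /M/s, Ea5 = 36.0 kJ/mol, ΔH5 = −35.0 kJ/mol)
    (constants at 0 °C)

The free catalyst reversibly binds either substrate, giving catalyst intermediate A from the left-handed one and catalyst intermediate B from the right-handed one, and each intermediate then couples with the coupling partner dissolving from the solid reagent. Catalyst intermediate A sheds its substrate at 24.5 /s but couples at 0.551 /s at most, so, because coupling is much slower, I treat binding as an equilibrium. Dividing the two rates of substrate loss then cancels the free catalyst and the coupling partner, leaving one number: 2.9 /M/s times 11 /M over 0.47 /M/s times 2.7 /M, a ratio of specificity constants, or selectivity factor, 25.1. It says that the fraction of left-handed substrate remaining equals the fraction of right-handed substrate remaining raised to that power. At the temperature of red, the constants' temperature dependence gives 15.0.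

I compute the small thing, the shortfall. With 1.00% of the left-handed substrate remaining, 83.2% of the right-handed substrate remains in green and 73.6% in red. The charge of solid reagent is worth 0.300 M of coupling partner, and reaching those points costs 0.231 M of it in green and 0.251 M in red, less than that charge.

But the number gives the path and not the distance along it, so I need a clock. With 0.0190 M of catalyst, the left-handed substrate follows integrated Michaelis–Menten kinetics with a half-saturation concentration of 0.140 M in green. Taking the coupling partner at 0.129 M, midway between its solubility and what the charge leaves, I reckon that green reaches that point in 1.97 min. The same sum for red, with 6.51 /M/s and 6.38 /M, gives 1.47 min. Both are shorter than 2.5 min, so I commit to left-handed product at 49.5% of the charge in both flasks.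

The forecast names left-handed product at 50% in green and left-handed product at 50% in red, holding that “The left-handed substrate is therefore consumed first”.

The simulation gives left-handed product at 49.3% in green and left-handed product at 49.7% in red.

In green, 8.58% of right-handed product, with bound substrate counted as unreacted, implies through 25.1 a shortfall from half the charge of 0.443%, and the simulated shortfall is 0.666%. The neighbouring flask is green with 0.600 equiv of solid reagent, which supplies 0.120 M of coupling partner, less than the 0.20 M of left-handed substrate. Its 1.66% of right-handed product implies through 25.1 28.6% of left-handed product, and that flask holds 27.6%. In that neighbouring flask, most of the two substrates together is held at the end by right-handed substrate, at 47.3%.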